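**Retrosynthetic overview**

1. Target 13 ⇐ 12 ⇐ 11: the phenol methyl ether (BBr3) and the pyrrole N‑SEM group (fluoride) are removed last.
2. Feature: in oxazole ring B the chlorinated C4 lies between N3 and C5, and C5 carries ring A. N3=C4(Cl)–C5(=O)Ar is therefore the α‑keto imidoyl chloride that an isocyanide gives on insertion into the C–Cl bond of the aroyl chloride of ring A. C2, which carries pyrrole ring C, can arrive as an sp3 carbon bearing a sulfonyl leaving group.
3. Ring B ⇒ C4–C5 and C4–Cl (isocyanide insertion), then O1–C2 (anionic closure with loss of sulfinate): 4‑methoxybenzoyl chloride 9 + α‑tosyl isocyanide 8.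
4. 8 ⇐ formamide 7 ⇐ aldehyde 3 + formamide 4 + p‑toluenesulfinic acid 5; 3 ⇐ pyrrole‑2‑carbaldehyde 1 by trichlorination and N‑SEM protection.
5. Ring order: rings A and C are bought (ring C is chlorinated in step 1); ring B is the only ring built, in step 5.

Key step: step 5

Assumption: p‑toluenesulfinic acid 5 is used as the free acid (purchased, or freshly liberated from its sodium salt with dilute HCl, which is not counted as a step). The target is achiral; 7, 8 and 10 are racemic at the sulfonyl‑bearing carbon, which is erased in step 5. SEM = 2‑(trimethylsilyl)ethoxymethyl.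

**Route**

Step 1
Reactants: 1 pyrrole‑2‑carbaldehyde
Product: 2 3,4,5‑trichloro‑1H‑pyrrole‑2‑carbaldehyde
Conditions: NCS (3.3 equiv), DMF, 0 °C→55 °C, dark
Reagents that add atoms: N‑chlorosuccinimide, O=C1CCC(=O)N1Cl
Why: Electrophilic aromatic chlorination of the pyrrole, which should take C4 and C5 first and the more deactivated C3 last, so that a small excess of reagent and gentle warming should carry all three free ring positions to C–Cl while the formyl group is untouched under ionic conditions.

Step 2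
Reactants: 2 3,4,5‑trichloro‑1H‑pyrrole‑2‑carbaldehyde
Product: 3 3,4,5‑trichloro‑1‑SEM‑pyrrole‑2‑carbaldehyde
Conditions: NaH (1.2 equiv), SEMCl (1.2 equiv), THF/DMF, 0 °C→rt
Reagents that add atoms: 2‑(trimethylsilyl)ethoxymethyl chloride, C[Si](C)(C)CCOCCl
Why: SN2 N‑alkylation of the sodium salt of the acidic trichloropyrrole by the reactive chloromethyl ether; the group blocks N–H chemistry (azafulvene formation, N‑acylation) in steps 3 to 5.

Step 3
Reactants: 3 3,4,5‑trichloro‑1‑SEM‑pyrrole‑2‑carbaldehyde, 4 formamide, 5 p‑toluenesulfinic acid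
Product: 7 N‑{(4‑methylphenylsulfonyl)[3,4,5‑trichloro‑1‑SEM‑pyrrol‑2‑yl]methyl}formamide (racemic), via bis‑formamide aminal 6 (not isolated)
Conditions: HCONH2 (2.5 equiv), Me3SiCl (2.2 equiv), PhMe/MeCN 1:1, 50 °C; then TolSO2H (1.5 equiv), 50 °C
Reagents that add atoms: none
Why: Three‑component Mannich‑type condensation to an α‑amido sulfone, the standard entry to α‑substituted TosMIC reagents: Me3SiCl takes up the water as the non‑enolisable aldehyde forms aminal 6, which ionises to an N‑formyliminium ion that the sulfinate captures through sulfur, giving the new stereocentre as a racemate.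

Step 4
Reactants: 7 N‑{(4‑methylphenylsulfonyl)[3,4,5‑trichloro‑1‑SEM‑pyrrol‑2‑yl]methyl}formamide
Product: 8 2,3,4‑trichloro‑5‑[isocyano(4‑methylphenylsulfonyl)methyl]‑1‑SEM‑pyrrole (racemic)
Conditions: POCl3 (2 equiv), Et3N (6 equiv), THF, −10 °C→5 °C
Reagents that add atoms: none
Why: Dehydration of a secondary formamide to an isocyanide with POCl3 and Et3N, kept cold because α‑sulfonyl isocyanides are sensitive to heat and to base; the stereocentre remains racemic.

Step 5
Reactants: 8 2,3,4‑trichloro‑5‑[isocyano(4‑methylphenylsulfonyl)methyl]‑1‑SEM‑pyrrole (1.1 equiv), 9 4‑methoxybenzoyl chloride (1.0 equiv)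
Product: 11 4‑chloro‑5‑(4‑methoxyphenyl)‑2‑(3,4,5‑trichloro‑1‑SEM‑pyrrol‑2‑yl)oxazole, via keto imidoyl chloride 10 (not isolated)
Conditions: PhMe (2 M), 60 °C, no base; then THF, DBU (2.2 equiv), −20 °C→rt
Reagents that add atoms: none
Why: Proposed new method: with no base present the terminal isocyanide carbon of 8 should attack the carbonyl carbon of 9 and take up the chloride in a concerted α‑addition (Nef isocyanide reaction, known for acyl chlorides with alkyl isocyanides and isocyanoacetates but not for α‑sulfonyl isocyanides), which sets C4–C5 and C4–Cl in 10. DBU should then remove the proton on the carbon flanked by the sulfonyl group, ring C and the imine nitrogen, and the delocalised 1‑oxa‑4‑azapentadienyl anion (an enolate in one resonance form, so that rotation about N3–C4 into the U‑shape is easy) should close through the ketone oxygen onto that carbon in a six‑electron 1,5‑electrocyclisation (formally 5‑endo) that forms O1–C2 and ring B. The ring nitrogen anion should then expel p‑toluenesulfinate from C2, as in the aromatising step of the van Leusen oxazole synthesis, which makes the sequence irreversible. The closest known reaction types are that sulfinate elimination and the 1,5‑electrocyclisation of acyl‑conjugated nitrile and azomethine ylides to oxazoles and oxazolines. No stereocentre is formed and the single racemic centre of 8 is erased. The step needs acylation at the isocyanide carbon and not at the acidic α‑carbon, secured by withholding base until 9 is consumed, and ring closure faster than loss of chloride from the anion, favoured by the fully substituted, N‑protected ring C that cannot ionise the sulfone and by the low temperature of base addition.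

Step 6
Reactants: 11 4‑chloro‑5‑(4‑methoxyphenyl)‑2‑(3,4,5‑trichloro‑1‑SEM‑pyrrol‑2‑yl)oxazole
Product: 12 4‑chloro‑5‑(4‑methoxyphenyl)‑2‑(3,4,5‑trichloro‑1H‑pyrrol‑2‑yl)oxazole
Conditions: Bu4NF (3 equiv), THF, 60 °C; 1 M HCl quench
Reagents that add atoms: none
Why: Fluoride‑induced SEM cleavage: attack at silicon triggers fragmentation to fluorotrimethylsilane, ethylene, formaldehyde and the pyrrolide, here a good leaving group because three chlorines and the oxazole stabilise the anion, while aryl chlorides, oxazole and methyl ether are inert to fluoride.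

Step 7
Reactants: 12 4‑chloro‑5‑(4‑methoxyphenyl)‑2‑(3,4,5‑trichloro‑1H‑pyrrol‑2‑yl)oxazole
Product: 13 4‑chloro‑5‑(4‑hydroxyphenyl)‑2‑(3,4,5‑trichloro‑1H‑pyrrol‑2‑yl)oxazole (target)
Conditions: BBr3 (4 equiv), CH2Cl2, −78 °C→rt; H2O
Reagents that add atoms: none
Why: Lewis‑acid cleavage of the aryl methyl ether, in which BBr3 coordinates the anisole oxygen and bromide removes the methyl group by SN2, followed by hydrolysis of the aryl borate on work‑up; the C–Cl bonds, the oxazole and the free pyrrole N–H should tolerate the reagent.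

**Compound list**

1 | pyrrole‑2‑carbaldehyde | O=Cc1ccc[nH]1 | starting material
2 | 3,4,5‑trichloro‑1H‑pyrrole‑2‑carbaldehyde | O=Cc1[nH]c(Cl)c(Cl)c1Cl | intermediate
3 | 3,4,5‑trichloro‑1‑{[2‑(trimethylsilyl)ethoxy]methyl}pyrrole‑2‑carbaldehyde | O=Cc1c(Cl)c(Cl)c(Cl)n1COCC[Si](C)(C)C | intermediate
4 | formamide | NC=O | starting material
5 | p‑toluenesulfinic acid | Cc1ccc(S(=O)O)cc1 | starting material
6 | N,N'‑{[3,4,5‑trichloro‑1‑SEM‑pyrrol‑2‑yl]methylene}bisformamide (not isolated) | O=CNC(NC=O)c1c(Cl)c(Cl)c(Cl)n1COCC[Si](C)(C)C | intermediate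
7 | N‑{(4‑methylphenylsulfonyl)[3,4,5‑trichloro‑1‑SEM‑pyrrol‑2‑yl]methyl}formamide (racemic) | O=CNC(c1c(Cl)c(Cl)c(Cl)n1COCC[Si](C)(C)C)S(=O)(=O)c1ccc(C)cc1 | intermediate
8 | 2,3,4‑trichloro‑5‑[isocyano(4‑methylphenylsulfonyl)methyl]‑1‑SEM‑pyrrole (racemic) | [C-]#[N+]C(c1c(Cl)c(Cl)c(Cl)n1COCC[Si](C)(C)C)S(=O)(=O)c1ccc(C)cc1 | intermediate
9 | 4‑methoxybenzoyl chloride | COc1ccc(C(=O)Cl)cc1 | starting material
10 | N‑{(4‑methylphenylsulfonyl)[3,4,5‑trichloro‑1‑SEM‑pyrrol‑2‑yl]methyl}‑2‑(4‑methoxyphenyl)‑2‑oxoacetimidoyl chloride (racemic, C=N geometry not defined, not isolated) | COc1ccc(C(=O)C(Cl)=NC(c2c(Cl)c(Cl)c(Cl)n2COCC[Si](C)(C)C)S(=O)(=O)c2ccc(C)cc2)cc1 | intermediate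
11 | 4‑chloro‑5‑(4‑methoxyphenyl)‑2‑(3,4,5‑trichloro‑1‑SEM‑pyrrol‑2‑yl)oxazole | COc1ccc(-c2oc(-c3c(Cl)c(Cl)c(Cl)n3COCC[Si](C)(C)C)nc2Cl)cc1 | intermediate
12 | 4‑chloro‑5‑(4‑methoxyphenyl)‑2‑(3,4,5‑trichloro‑1H‑pyrrol‑2‑yl)oxazole | COc1ccc(-c2oc(-c3[nH]c(Cl)c(Cl)c3Cl)nc2Cl)cc1 | intermediate
13 | 4‑chloro‑5‑(4‑hydroxyphenyl)‑2‑(3,4,5‑trichloro‑1H‑pyrrol‑2‑yl)oxazole | Oc1ccc(-c2oc(-c3[nH]c(Cl)c(Cl)c3Cl)nc2Cl)cc1 | target

**Step count**

Total: 7 steps. Longest linear sequence: 7 steps (1 → 13); 4, 5 and 9 enter as purchased materials.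

**Steps most likely to fail**

Step 5 (proposed new method). The insertion of an electron‑poor α‑sulfonyl isocyanide into an electron‑rich aroyl chloride may be slow, so that thermal decomposition of 8 competes. After base addition the anion may lose chloride to a nitrile ylide, DBU may attack C4 of the imidoyl chloride, or adventitious water may hydrolyse 10 before ring closure. Fallback with known chemistry, setting out from 3 and returning at 11:
- Aldehyde 3 would be oxidised (NaClO2, NaH2PO4, 2‑methyl‑2‑butene, t‑BuOH/H2O; Pinnick oxidation) to 3,4,5‑trichloro‑1‑SEM‑pyrrole‑2‑carboxylic acid F1.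
- F1 would be converted with oxalyl chloride and catalytic DMF into 3,4,5‑trichloro‑1‑SEM‑pyrrole‑2‑carbonyl chloride F2.
- F2 would acylate commercial 2‑amino‑1‑(4‑methoxyphenyl)ethanone hydrochloride (Et3N, CH2Cl2, 0 °C) to give the keto amide N‑[2‑(4‑methoxyphenyl)‑2‑oxoethyl]‑3,4,5‑trichloro‑1‑SEM‑pyrrole‑2‑carboxamide F3.
- Robinson–Gabriel cyclodehydration under conditions that spare SEM (PPh3, I2, Et3N, CH2Cl2) should give 5‑(4‑methoxyphenyl)‑2‑(3,4,5‑trichloro‑1‑SEM‑pyrrol‑2‑yl)oxazole F4.
- Electrophilic chlorination of F4 with NCS (MeCN, 50 °C) at C4 of ring B should then give 11; C4 is the only unsubstituted heteroaryl position and the β‑carbon of the O1–C5=C4 enol ether.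

Step 3. Condensation at the formyl group, which is flanked by the N‑SEM group and the C3 chlorine, may be slow, and the HCl released may partly remove the SEM group or ionise the product sulfone. Fallback, setting out from 3 and returning at 7:
- LiN(SiMe3)2 (THF, 0 °C; aza‑Peterson olefination) would convert 3 into the N‑trimethylsilyl aldimine N‑(trimethylsilyl)‑1‑[3,4,5‑trichloro‑1‑SEM‑pyrrol‑2‑yl]methanimine F5.
- N‑formylation of F5 with acetic formic anhydride would give the N‑formyl imine N‑{[3,4,5‑trichloro‑1‑SEM‑pyrrol‑2‑yl]methylene}formamide F6 in the flask.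
- p‑Toluenesulfinic acid 5 would add across the C=N bond of F6 to give 7 under water‑free conditions without strong acid.

Step 1. Chlorination may stop before the deactivated C3 is substituted, or over‑chlorination to non‑aromatic chloropyrrolenines and N‑chlorination may erode the material. Fallback, setting out from 1 and returning at 3 (compound 2 is bypassed):
- Aldehyde 1 would first be N‑protected (NaH, SEMCl, THF) to 1‑SEM‑pyrrole‑2‑carbaldehyde F7.
- F7 is a more nucleophilic N‑alkyl pyrrole without an N–H, and exhaustive chlorination with NCS (3.3 equiv, MeCN, 50 °C) should give 3 directly.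

**Further compounds**

F1 | step 5 | 3,4,5‑trichloro‑1‑SEM‑pyrrole‑2‑carboxylic acid | OC(=O)c1c(Cl)c(Cl)c(Cl)n1COCC[Si](C)(C)C
F2 | step 5 | 3,4,5‑trichloro‑1‑SEM‑pyrrole‑2‑carbonyl chloride | O=C(Cl)c1c(Cl)c(Cl)c(Cl)n1COCC[Si](C)(C)C
F3 | step 5 | N‑[2‑(4‑methoxyphenyl)‑2‑oxoethyl]‑3,4,5‑trichloro‑1‑SEM‑pyrrole‑2‑carboxamide | COc1ccc(C(=O)CNC(=O)c2c(Cl)c(Cl)c(Cl)n2COCC[Si](C)(C)C)cc1
F4 | step 5 | 5‑(4‑methoxyphenyl)‑2‑(3,4,5‑trichloro‑1‑SEM‑pyrrol‑2‑yl)oxazole | COc1ccc(-c2cnc(-c3c(Cl)c(Cl)c(Cl)n3COCC[Si](C)(C)C)o2)cc1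
F5 | step 3 | N‑(trimethylsilyl)‑1‑[3,4,5‑trichloro‑1‑SEM‑pyrrol‑2‑yl]methanimine | C[Si](C)(C)N=Cc1c(Cl)c(Cl)c(Cl)n1COCC[Si](C)(C)C
F6 | step 3 | N‑{[3,4,5‑trichloro‑1‑SEM‑pyrrol‑2‑yl]methylene}formamide | O=CN=Cc1c(Cl)c(Cl)c(Cl)n1COCC[Si](C)(C)C
F7 | step 1 | 1‑SEM‑pyrrole‑2‑carbaldehyde | O=Cc1cccn1COCC[Si](C)(C)C
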